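## Retrosynthetic overview
- Sophoranone (**5**) is an intact (2S)-7,4'-dihydroxyflavanone core carrying three prenyl groups (C8, C3', C5'). The C2 stereocentre is bought in (S)-liquiritigenin (**1**) and never touched.
- Disconnect the C8 prenyl as a photochemical O→C [1,3]-prenyl shift from a 7-O-prenyl ether (**4**). The 7-O-prenyl group also protects the 7-OH during the B-ring step.
- Disconnect the two B-ring prenyls as a photochemical ortho C–H prenylation of the 4'-phenolate of **3**.
- The 7-O-prenyl ether **3** comes from pKa-selective O-prenylation of **1**. Order: 7-O-prenylation, then B-ring bis-C-prenylation, then A-ring O→C shift.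

Assumptions:
- (S)-Liquiritigenin is commercially available.
- In the final shift, C8 is favoured over C6 (less hindered, flanked by the ring oxygen), and the C6 isomer is removable by chromatography.

## Route

**Step 1**
Reactants: **1** (S)-liquiritigenin; **2** prenyl bromide
Product: **3** (2S)-7-O-prenyl-4'-hydroxyflavanone (7-O-prenylliquiritigenin)
Conditions: **2** (1.05 equiv), K2CO3 (1.2 equiv), acetone, 20 °C, 12 h
Reagents that add atoms: prenyl bromide, CC(C)=CCBr
Why: The 7-OH (pKa ≈ 7.5, para to the carbonyl) is deprotonated far before the 4'-OH (pKa ≈ 10), so Williamson etherification is selective for O7. The 7-phenolate also deactivates the ketone toward E1cB ring opening, so C2 is not racemised, and no new stereocentre forms.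

**Step 2**
Reactants: **3**; **2** prenyl bromide
Product: **4** (2S)-7-O-prenyl-3',5'-diprenyl-4'-hydroxyflavanone
Conditions: **2** (2.8 equiv), K2CO3 (3 equiv), MeCN, 15 °C, 370 nm LEDs, 24 h, N2
Reagents that add atoms: prenyl bromide, CC(C)=CCBr
Why: Proposed new method: visible-edge/near-UV excitation of the 4'-aryl-phenolate (or its ion pair with prenyl bromide) gives single-electron transfer to C–Br. This forms a phenoxyl/prenyl radical pair, which couples at the ortho carbon through the less hindered allyl terminus. That gives a 6-prenylcyclohexa-2,4-dienone, which tautomerises to the ortho-prenylphenol; the cycle repeats at the second ortho position, and the blocked para position and the two blocked ortho positions stop further reaction. The closest known reactions are photochemical alkylation of phenolates/naphtholates with alkyl halides and the photo-Claisen radical-pair coupling. Irradiating only at the phenolate's absorption edge, at low temperature with sparingly soluble base, suppresses dark SN2 O-prenylation. C2 is not involved; the conditions are mild and the ring oxygen and 7-O-prenyl ether are inert.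

**Step 3**
Reactant: **4**
Product: **5** sophoranone, (2S)-7,4'-dihydroxy-8,3',5'-triprenylflavanone
Conditions: hν (310 nm LEDs), PhMe, 15 °C, 6 h, N2
Reagents that add atoms: none (isomerisation)
Why: Photo-Claisen-type [1,3] O→C shift. The aroyl chromophore's excited state homolyses the weak aryl–O/allyl bond (Ar–O–CH2 of the prenyl ether) to a caged phenoxyl/prenyl radical pair. Recombination at the primary prenyl terminus onto C8 gives a dienone that tautomerises to the 7-OH/8-prenyl phenol. No reagent is added, so there is no over-alkylation; the conditions are neutral, so C2 is retained. The free hindered 4'-OH and the other prenyl alkenes are untouched under these conditions.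

## Compound list
1 | (S)-liquiritigenin, (2S)-7,4'-dihydroxyflavanone | Oc1ccc([C@@H]2CC(=O)c3ccc(O)cc3O2)cc1 | starting material
2 | prenyl bromide, 1-bromo-3-methylbut-2-ene | CC(C)=CCBr | starting material
3 | (2S)-7-O-prenyl-4'-hydroxyflavanone | Oc1ccc([C@@H]2CC(=O)c3ccc(OCC=C(C)C)cc3O2)cc1 | intermediate
4 | (2S)-7-O-prenyl-3',5'-diprenyl-4'-hydroxyflavanone | CC(C)=CCc1cc([C@@H]2CC(=O)c3ccc(OCC=C(C)C)cc3O2)cc(CC=C(C)C)c1O | intermediate
5 | sophoranone | CC(C)=CCc1cc([C@@H]2CC(=O)c3ccc(O)c(CC=C(C)C)c3O2)cc(CC=C(C)C)c1O | target

Atom check: **1** is C15H12O4. Each prenylation replaces one H with C5H9, so **3** is C20H20O4 and **4** is C30H36O4. Step 3 is an isomerisation, so **5** is C30H36O4, matching the target.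

## Totals
Total steps: 3. Longest linear sequence: 3.

## Three steps most likely to fail
1. **Step 2 (proposed new method).** Risks are dark O-prenylation, reverse-prenyl coupling and partial racemisation from the carbonate base.
   - Fallback (known chemistry, different approach): 4'-O-allylation, thermal aromatic Claisen to the 3'-allyl phenol, and a repeat of O-allylation/Claisen to give the 3',5'-diallyl phenol. Then cross-metathesis with 2-methyl-2-butene (Hoveyda–Grubbs II) converts both allyls to prenyls. The enantiomeric excess would be checked by chiral HPLC.
2. **Step 3.** The photo-[1,3] shift may give C6 and reverse-prenyl isomers or simple cleavage to the 7-OH compound.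
   - Fallback (known chemistry, different approach): Pd(0)/morpholine removes the 7-O-prenyl group to give the 7-OH compound. Then 7-O-allylation, Claisen to the 8-allyl compound (regioselective for C8 in 7-allyloxychromanoids) and cross-metathesis with 2-methyl-2-butene give the 8-prenyl product.
3. **Step 1.** Over-alkylation at O4' or some epimerisation could occur.
   - Fallback (known chemistry, different approach): Mitsunobu etherification with prenol (PPh3, DIAD, THF, 0 °C). It is neutral, so racemisation is avoided, and the more acidic 7-OH reacts selectively.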